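**Retrosynthetic overview**

1. Numbering (octahydronaphthalene, also used for the matching atoms of open-chain precursors): C1 carbinol, C2 ester-bearing carbon, C4 methyl, C4a/C8a ring fusion, C5 acetyl, C6 sec-butyl, C7=C8. Endgame: acylate the C2 oxygen with a mono-protected (E)-3-methylglutaconic acid, reduce a C1 ketone by axial hydride attack, then free the acid.
2. Key disconnection: the trans-decalin is opened at C4a–C8a and at C6–C7 to one acyclic chain, a β,γ-unsaturated (Z)-iodovinyl ketone that also carries an α-(1-acetoxyalkyl) enone. Ring B closes first (enolate Michael addition/E1cB) and ring A second (6-endo vinyl radical cyclization), in one flask.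
3. Enabling feature: the acetyl-bearing C5 lies between C4a and C6, so the one methyl ketone, as its Morita–Baylis–Hillman-type acetate, makes C4a and then C6 electrophilic in turn. The C1 oxygen, raised to a ketone, acidifies C8a, and the cis C7=C8 bond of ring A is carried as a (Z)-iodoalkene so that C7 reacts as an sp2 radical.
4. Chain assembly: a cis-α-methyl-γ-lactone from propanoic acid and (R)-PMB glycidyl ether sets C2 and C4; it is taken on to an alkynone, which undergoes reductive aldol with (R)-2-methylbutanal (C6 and the sec-butyl centre); propargylation, iodination, diimide reduction and oxidation finish the chain.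

Key step: step 17

Remark: (R)-2-methylbutanoic acid, (R)-PMB glycidyl ether and the Reformatsky reagent BrZnCH2CO2t-Bu are taken as purchased. The two carbinol centres that are destroyed later (acetoxy carbon = future C6, open-chain hydroxyl carbon = future C1) are carried as epimer mixtures.

**Step 1**
Reactants: 1 propanoic acid; 2 (R)-2-{[(4-methoxybenzyl)oxy]methyl}oxirane
Product: 5 (5R)-5-{[(4-methoxybenzyl)oxy]methyl}-3-methyldihydrofuran-2(3H)-one (C3 epimers), via dilithium enediolate 3 (not isolated), via hydroxy acid 4 (not isolated)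
Conditions: LiN(i-Pr)2 (2.2 equiv), THF/HMPA, 0 → 45 °C; aq. HCl; TsOH (cat.), PhMe, 23 °C
Reagents that add atoms: none
Why: Creger alkylation: the α-carbon of the carboxylic acid dianion opens the terminal epoxide at its CH2 group by SN2, so the C–O stereocentre of 2 is untouched, and acid closes the γ-lactone; the methyl-bearing C3 forms without control and is set in step 2.

**Step 2**
Reactants: 5 lactone (C3 epimers)
Product: 7 (3R,5R)-5-{[(4-methoxybenzyl)oxy]methyl}-3-methyldihydrofuran-2(3H)-one (cis), via lithium enolate 6 (not isolated)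
Conditions: LiN(i-Pr)2 (1.1 equiv), THF, −78 °C; then 2,6-di-tert-butyl-4-methylphenol, −78 °C
Reagents that add atoms: none
Why: Enolate protonation under substrate control: deprotonation flattens C3 and the bulky phenol delivers the proton to the enolate face anti to the C5 CH2OPMB group, which should leave the methyl group cis to it (3R).

**Step 3**
Reactants: 7 cis-lactone
Product: 8 (3R,5R)-5-{[(4-methoxybenzyl)oxy]methyl}-3-methyltetrahydrofuran-2-ol (lactol, anomers)
Conditions: i-Bu2AlH (1.1 equiv), CH2Cl2, −78 °C; aq. KNaC4H4O6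
Reagents that add atoms: none
Why: Lactone-to-lactol reduction: at −78 °C the tetrahedral aluminium lactolate survives until work-up, so reduction stops at the aldehyde oxidation level and no stereocentre is touched.

**Step 4**
Reactants: 8 lactol
Product: 9 (2R,4R)-1-[(4-methoxybenzyl)oxy]-4-methylhex-5-yn-2-ol
Conditions: dimethyl (1-diazo-2-oxopropyl)phosphonate, K2CO3, MeOH, 0 → 23 °C
Reagents that add atoms: dimethyl (1-diazo-2-oxopropyl)phosphonate, CC(=O)C(=[N+]=[N-])P(=O)(OC)OC
Why: Ohira–Bestmann (Seyferth–Gilbert) homologation of the open hydroxy aldehyde form gives the terminal alkyne, and the mild K2CO3/MeOH conditions at low temperature should keep the α-methyl centre from epimerizing.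

**Step 5**
Reactants: 9 alkynol
Product: 10 tert-butyl{[(2R,4R)-1-[(4-methoxybenzyl)oxy]-4-methylhex-5-yn-2-yl]oxy}dimethylsilane
Conditions: TBSCl, imidazole, DMF, 23 °C
Reagents that add atoms: tert-butyldimethylsilyl chloride, CC(C)(C)[Si](C)(C)Cl
Why: Silyl ether formation on the secondary alcohol protects the future C2 oxygen through the organometallic and base steps, and no stereocentre is formed.

**Step 6**
Reactants: 10 silyl ether alkyne
Product: 12 (5R,7R)-7-[(tert-butyldimethylsilyl)oxy]-8-[(4-methoxybenzyl)oxy]-5-methyloct-3-yn-2-one, via lithium acetylide 11 (not isolated)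
Conditions: n-BuLi, THF, −78 °C; N-methoxy-N-methylacetamide, −78 → 0 °C; aq. NH4Cl
Reagents that add atoms: N-methoxy-N-methylacetamide, CON(C)C(C)=O
Why: Acylation of the lithium acetylide by a Weinreb amide stops at the chelated tetrahedral adduct, so the alkynone, whose propargylic C–H at the methyl centre is acidic, is released only on work-up and is neither over-added nor epimerized.

**Step 7**
Reactants: 13 (R)-2-methylbutanoic acid
Product: 14 (R)-2-methylbutan-1-ol
Conditions: LiAlH4, Et2O, 0 → 23 °C
Reagents that add atoms: none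
Why: Hydride reduction of the acid to the primary alcohol does not involve the α-carbon, so the (R) centre is kept.

**Step 8**
Reactants: 14 (R)-2-methylbutan-1-ol
Product: 15 (R)-2-methylbutanal
Conditions: TEMPO (1 mol %), KBr (10 mol %), NaOCl, aq. NaHCO3/CH2Cl2, 0 °C
Reagents that add atoms: none
Why: Anelli oxidation (TEMPO/NaOCl) is fast at 0 °C in a buffered two-phase system, which should give the α-branched aldehyde without racemization; it is used at once as a CH2Cl2 solution.

**Step 9**
Reactants: 12 alkynone; 15 (R)-2-methylbutanal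
Product: 17 (3Z,5R,7R)-3-[(2R)-1-hydroxy-2-methylbutyl]-7-[(tert-butyldimethylsilyl)oxy]-8-[(4-methoxybenzyl)oxy]-5-methyloct-3-en-2-one (carbinol epimers), via aluminium allenolate 16 (not isolated)
Conditions: i-Bu2AlH (1.5 equiv), HMPA (3 equiv), THF, 0 °C; then 15, −78 → 0 °C
Reagents that add atoms: none
Why: Reductive aldol: i-Bu2AlH–HMPA adds hydride to the alkyne carbon β to the carbonyl group (conjugate hydroalumination) and the aluminium allenolate 16 attacks the aldehyde through its α-carbon on the side away from the β-substituent, which should give the (Z)-alkene of a Morita–Baylis–Hillman-type adduct; the carbinol centre forms as an epimer mixture that step 17 erases.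

**Step 10**
Reactants: 17 allylic alcohol
Product: 18 (3Z,5R,7R)-3-[(2R)-1-acetoxy-2-methylbutyl]-7-[(tert-butyldimethylsilyl)oxy]-8-[(4-methoxybenzyl)oxy]-5-methyloct-3-en-2-one (acetate epimers)
Conditions: Ac2O, pyridine, DMAP (cat.), CH2Cl2, 0 °C
Reagents that add atoms: acetic anhydride, CC(=O)OC(C)=O
Why: Acylation of the allylic alcohol turns it into the leaving group for the later E1cB step and forms no stereocentre.

**Step 11**
Reactants: 18 PMB ether
Product: 19 (3Z,5R,7R)-3-[(2R)-1-acetoxy-2-methylbutyl]-7-[(tert-butyldimethylsilyl)oxy]-8-hydroxy-5-methyloct-3-en-2-one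
Conditions: DDQ, CH2Cl2/pH 7 buffer, 0 °C
Reagents that add atoms: none
Why: Oxidative cleavage of the electron-rich PMB ether by DDQ (hydride abstraction, hemiacetal hydrolysis) is selective over the silyl ether, the allylic acetate and the enone.

**Step 12**
Reactants: 19 primary alcohol
Product: 20 (2R,4R,5Z)-6-[(2R)-1-acetoxy-2-methylbutyl]-2-[(tert-butyldimethylsilyl)oxy]-4-methyl-7-oxooct-5-enal
Conditions: Dess–Martin periodinane, NaHCO3, CH2Cl2, 0 → 23 °C
Reagents that add atoms: none
Why: Dess–Martin oxidation under buffered, non-basic conditions gives the α-silyloxy aldehyde without epimerization of the adjacent centre.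

**Step 13**
Reactants: 20 aldehyde
Product: 21 (5R,7R,8Z)-9-[(2R)-1-acetoxy-2-methylbutyl]-5-[(tert-butyldimethylsilyl)oxy]-4-hydroxy-7-methylundec-8-en-1-yn-10-one (C4 epimers)
Conditions: In powder, propargyl bromide, THF/aq. NH4Cl, 23 °C
Reagents that add atoms: propargyl bromide, C#CCBr
Why: Indium-mediated Barbier propargylation in aqueous THF adds to the aldehyde in preference to the ketone and, with unsubstituted propargyl bromide, gives the homopropargylic alcohol; the new carbinol centre is uncontrolled and is oxidized in step 16.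

**Step 14**
Reactants: 21 terminal alkyne
Product: 22 (5R,7R,8Z)-9-[(2R)-1-acetoxy-2-methylbutyl]-5-[(tert-butyldimethylsilyl)oxy]-4-hydroxy-1-iodo-7-methylundec-8-en-1-yn-10-one
Conditions: NIS, AgNO3 (10 mol %), acetone, 23 °C, dark
Reagents that add atoms: N-iodosuccinimide, O=C1CCC(=O)N1I
Why: AgNO3-catalysed electrophilic iodination of the terminal alkyne (silver acetylide, then iodine transfer from NIS) gives the 1-iodoalkyne under neutral conditions.

**Step 15**
Reactants: 22 iodoalkyne
Product: 23 (1Z,5R,7R,8Z)-9-[(2R)-1-acetoxy-2-methylbutyl]-5-[(tert-butyldimethylsilyl)oxy]-4-hydroxy-1-iodo-7-methylundeca-1,8-dien-10-one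
Conditions: 2-nitrobenzenesulfonyl hydrazide, Et3N, THF/i-PrOH, 23 °C
Reagents that add atoms: none
Why: Diimide reduction: diazene, released in the flask from the sulfonyl hydrazide, transfers two hydrogen atoms to one face of the iodoalkyne in a concerted syn addition, which gives the (Z)-iodoalkene and leaves the hindered trisubstituted enone alone.

**Step 16**
Reactants: 23 homoallylic alcohol
Product: 24 (1Z,5R,7R,8Z)-9-[(2R)-1-acetoxy-2-methylbutyl]-5-[(tert-butyldimethylsilyl)oxy]-1-iodo-7-methylundeca-1,8-diene-4,10-dione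
Conditions: Dess–Martin periodinane, NaHCO3, CH2Cl2, 0 °C
Reagents that add atoms: none
Why: Dess–Martin oxidation of the homoallylic alcohol under buffered conditions gives the β,γ-unsaturated ketone without shift of the double bond into conjugation; 24 is used at once.

**Step 17**
Reactants: 24 acyclic iodo dienedione
Product: 27 trans-fused 5-acetyl-6-[(2R)-butan-2-yl]-2-[(tert-butyldimethylsilyl)oxy]-4-methyl-3,4,4a,5,6,8a-hexahydronaphthalen-1(2H)-one (all ring centres as in the target), via lithium dienolate 25 (not isolated), via iodovinyl cyclohexanone 26 (not isolated)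
Conditions: LiN(SiMe3)2 (1.05 equiv), THF, −78 → 0 °C; then, same flask, Bu3SnH (1.3 equiv, syringe pump), Et3B (0.3 equiv), air, PhMe, 23 °C
Reagents that add atoms: none
Why: LiN(SiMe3)2 removes a proton from the CH2 between the ketone and the iodoalkene (future C8a) to give dienolate 25, whose α-carbon adds to the enone β-carbon (future C4a) in a 6-(enolendo)-exo-trig Michael addition that closes ring B, and the β-acetoxy enolate so formed expels acetate (E1cB) to leave the (E)-alkylidene ketone 26, the whole being the intramolecular form of the known SN2′ alkylation of Morita–Baylis–Hillman acetates by enolates. Bu3SnH/Et3B/air then turns the C–I bond into a vinyl radical at C7, which adds to the β-carbon of the new enone (C6) in a 6-endo-trig closure of ring A, the known course of vinyl radicals that face an α-substituted enone or acrylate, and the α-keto radical at C5 takes hydrogen from the stannane. C4a is controlled by the C4 methyl centre through A(1,3) strain (C4–H eclipses the enone, so the tether reaches the face that leaves methyl and the C5 arm equatorial in the chair), and C8a is controlled by the (Z)-enolate, which places the iodovinyl group equatorial and trans to the C5 arm, the arrangement also favoured at equilibrium for this enolizable centre; the C2 silyl ether then sits axial next to the enolate, where it avoids A(1,2) strain. C6 is controlled by the alkene geometry of 26: both acetate epimers eliminate through the enolate conformer that keeps hydrogen, not sec-butyl, syn to the enolate substituent, which puts sec-butyl cis to C4a on the alkene and hence pseudoaxial, on the face of H-4a, once C7 has bonded to C6. C5 is controlled by its neighbour, since hydrogen is delivered to the radical anti to the pseudoaxial sec-butyl group, which leaves acetyl equatorial and cis to sec-butyl. The selectivities needed are α- over γ-attack of the dienolate and 6-endo over 5-exo attack of the radical; the first is secured by ring size (six against eight) and the second by the fully substituted, electron-poor α-carbon of the enone, while a low stannane concentration keeps the vinyl radical from being reduced first.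

**Step 18**
Reactants: 27 silyl ether decalone
Product: 28 trans-fused 5-acetyl-6-[(2R)-butan-2-yl]-2-hydroxy-4-methyl-3,4,4a,5,6,8a-hexahydronaphthalen-1(2H)-one (axial C2 hydroxyl)
Conditions: HF·pyridine, THF, 0 → 23 °C
Reagents that add atoms: none
Why: Fluoride-mediated desilylation under weakly acidic conditions frees the axial C2 hydroxyl without enolizing the α-ketol or conjugating the β,γ-double bond.

**Step 19**
Reactants: 29 methyl 3-oxobutanoate
Product: 30 methyl (E)-3-{[(trifluoromethyl)sulfonyl]oxy}but-2-enoate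
Conditions: Tf2O, aq. Me4NOH, hexanes, 5 °C
Reagents that add atoms: trifluoromethanesulfonic anhydride, O=S(=O)(OS(=O)(=O)C(F)(F)F)C(F)(F)F
Why: O-triflation of the non-chelated tetramethylammonium enolate of the β-keto ester in a two-phase system gives the (E)-enol triflate (methyl cis to the ester), whereas a chelating lithium enolate would give (Z).

**Step 20**
Reactants: 30 enol triflate
Product: 31 5-tert-butyl 1-methyl (E)-3-methylpent-2-enedioate
Conditions: BrZnCH2CO2t-Bu, Pd(PPh3)4 (5 mol %), THF, 23 → 50 °C
Reagents that add atoms: (2-tert-butoxy-2-oxoethyl)zinc bromide, CC(C)(C)OC(=O)C[Zn]Br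
Why: Negishi coupling of the enol triflate with the Reformatsky reagent under zerovalent palladium catalysis (oxidative addition, transmetalation, reductive elimination) proceeds with retention of alkene geometry and so fixes the (E)-3-methylglutaconate.

**Step 21**
Reactants: 31 mixed diester
Product: 32 (E)-5-tert-butoxy-3-methyl-5-oxopent-2-enoic acid
Conditions: Me3SnOH, 1,2-dichloroethane, 70 °C; aq. HCl
Reagents that add atoms: trimethyltin hydroxide, C[Sn](C)(C)O
Why: Me3SnOH cleaves the methyl ester under near-neutral conditions (tin carboxylate, then acid), which leaves the tert-butyl ester and the alkene geometry untouched.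

**Step 22**
Reactants: 28 ketol; 32 half-ester acid
Product: 33 C2 ester of 28 with 32 (5-tert-butyl 1-decalinyl (E)-3-methylpent-2-enedioate, C1 ketone)
Conditions: EDC·HCl, DMAP (0.2 equiv), CH2Cl2, 0 °C
Reagents that add atoms: none
Why: Steglich esterification (carbodiimide activation, DMAP acyl transfer) acylates the only hydroxyl group, and low temperature with little DMAP limits E/Z drift of the activated enoate.

**Step 23**
Reactants: 33 keto ester
Product: 34 tert-butyl ester of the target ((1S)-alcohol)
Conditions: NaBH4 (1.0 equiv), MeOH/THF, −78 → −40 °C; AcOH quench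
Reagents that add atoms: none
Why: Hydride reduction: the α-acyloxy cyclohexanone is more electrophilic and less hindered than the methyl ketone, and NaBH4 attacks it axially, anti to the axial C2 acyloxy group (polar Felkin–Anh), which gives the equatorial (1S) alcohol.

**Step 24**
Reactants: 34 tert-butyl ester
Product: 35 target, (1S,2R,4R,4aS,5S,6S,8aR)-5-acetyl-6-[(2R)-butan-2-yl]-1-hydroxy-4-methyl-1,2,3,4,4a,5,6,8a-octahydronaphthalen-2-yl hydrogen (E)-3-methylpent-2-enedioate
Conditions: CF3CO2H/CH2Cl2 (1:4), 0 °C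
Reagents that add atoms: none
Why: Acidolysis of the tert-butyl ester (protonation, loss of the tert-butyl cation as 2-methylpropene) frees the carboxylic acid and does not touch the secondary ester, the ketone or the alkene.

**Compound list**

1 | propanoic acid | CCC(=O)O | starting material
2 | (R)-2-{[(4-methoxybenzyl)oxy]methyl}oxirane | COc1ccc(COC[C@H]2CO2)cc1 | starting material
3 | dilithium enediolate of propanoic acid | CC=C(O[Li])O[Li] | intermediate
4 | (4R)-4-hydroxy-5-[(4-methoxybenzyl)oxy]-2-methylpentanoic acid (C2 epimers) | COc1ccc(COC[C@H](O)CC(C)C(=O)O)cc1 | intermediate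
5 | (5R)-5-{[(4-methoxybenzyl)oxy]methyl}-3-methyldihydrofuran-2(3H)-one (C3 epimers) | COc1ccc(COC[C@H]2CC(C)C(=O)O2)cc1 | intermediate
6 | lithium enolate of lactone 5 | COc1ccc(COC[C@H]2CC(C)=C(O[Li])O2)cc1 | intermediate
7 | (3R,5R)-5-{[(4-methoxybenzyl)oxy]methyl}-3-methyldihydrofuran-2(3H)-one | COc1ccc(COC[C@H]2C[C@@H](C)C(=O)O2)cc1 | intermediate
8 | (3R,5R)-5-{[(4-methoxybenzyl)oxy]methyl}-3-methyltetrahydrofuran-2-ol (anomers) | COc1ccc(COC[C@H]2C[C@@H](C)C(O)O2)cc1 | intermediate
9 | (2R,4R)-1-[(4-methoxybenzyl)oxy]-4-methylhex-5-yn-2-ol | COc1ccc(COC[C@H](O)C[C@@H](C)C#C)cc1 | intermediate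
10 | tert-butyl{[(2R,4R)-1-[(4-methoxybenzyl)oxy]-4-methylhex-5-yn-2-yl]oxy}dimethylsilane | COc1ccc(COC[C@H](O[Si](C)(C)C(C)(C)C)C[C@@H](C)C#C)cc1 | intermediate
11 | lithium acetylide of 10 | COc1ccc(COC[C@H](O[Si](C)(C)C(C)(C)C)C[C@@H](C)C#C[Li])cc1 | intermediate
12 | (5R,7R)-7-[(tert-butyldimethylsilyl)oxy]-8-[(4-methoxybenzyl)oxy]-5-methyloct-3-yn-2-one | COc1ccc(COC[C@H](O[Si](C)(C)C(C)(C)C)C[C@@H](C)C#CC(C)=O)cc1 | intermediate
13 | (R)-2-methylbutanoic acid | CC[C@@H](C)C(=O)O | starting material
14 | (R)-2-methylbutan-1-ol | CC[C@@H](C)CO | intermediate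
15 | (R)-2-methylbutanal | CC[C@@H](C)C=O | intermediate
16 | diisobutylaluminium allenolate from 12 | COc1ccc(COC[C@H](O[Si](C)(C)C(C)(C)C)C[C@@H](C)C=C=C(C)O[Al](CC(C)C)CC(C)C)cc1 | intermediate
17 | (3Z,5R,7R)-3-[(2R)-1-hydroxy-2-methylbutyl]-7-[(tert-butyldimethylsilyl)oxy]-8-[(4-methoxybenzyl)oxy]-5-methyloct-3-en-2-one (carbinol epimers) | COc1ccc(COC[C@H](O[Si](C)(C)C(C)(C)C)C[C@@H](C)/C=C(\C(C)=O)C(O)[C@H](C)CC)cc1 | intermediate
18 | acetate of 17 | COc1ccc(COC[C@H](O[Si](C)(C)C(C)(C)C)C[C@@H](C)/C=C(\C(C)=O)C(OC(C)=O)[C@H](C)CC)cc1 | intermediate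
19 | (3Z,5R,7R)-3-[(2R)-1-acetoxy-2-methylbutyl]-7-[(tert-butyldimethylsilyl)oxy]-8-hydroxy-5-methyloct-3-en-2-one | OC[C@H](O[Si](C)(C)C(C)(C)C)C[C@@H](C)/C=C(\C(C)=O)C(OC(C)=O)[C@H](C)CC | intermediate
20 | (2R,4R,5Z)-6-[(2R)-1-acetoxy-2-methylbutyl]-2-[(tert-butyldimethylsilyl)oxy]-4-methyl-7-oxooct-5-enal | O=C[C@H](O[Si](C)(C)C(C)(C)C)C[C@@H](C)/C=C(\C(C)=O)C(OC(C)=O)[C@H](C)CC | intermediate
21 | (5R,7R,8Z)-9-[(2R)-1-acetoxy-2-methylbutyl]-5-[(tert-butyldimethylsilyl)oxy]-4-hydroxy-7-methylundec-8-en-1-yn-10-one (C4 epimers) | C#CCC(O)[C@H](O[Si](C)(C)C(C)(C)C)C[C@@H](C)/C=C(\C(C)=O)C(OC(C)=O)[C@H](C)CC | intermediate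
22 | 1-iodoalkyne of 21 | IC#CCC(O)[C@H](O[Si](C)(C)C(C)(C)C)C[C@@H](C)/C=C(\C(C)=O)C(OC(C)=O)[C@H](C)CC | intermediate
23 | (1Z,5R,7R,8Z)-9-[(2R)-1-acetoxy-2-methylbutyl]-5-[(tert-butyldimethylsilyl)oxy]-4-hydroxy-1-iodo-7-methylundeca-1,8-dien-10-one | I/C=C\CC(O)[C@H](O[Si](C)(C)C(C)(C)C)C[C@@H](C)/C=C(\C(C)=O)C(OC(C)=O)[C@H](C)CC | intermediate
24 | (1Z,5R,7R,8Z)-9-[(2R)-1-acetoxy-2-methylbutyl]-5-[(tert-butyldimethylsilyl)oxy]-1-iodo-7-methylundeca-1,8-diene-4,10-dione | I/C=C\CC(=O)[C@H](O[Si](C)(C)C(C)(C)C)C[C@@H](C)/C=C(\C(C)=O)C(OC(C)=O)[C@H](C)CC | intermediate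
25 | lithium (Z)-dienolate of 24 | [Li]O/C(=C\C=C/I)[C@H](O[Si](C)(C)C(C)(C)C)C[C@@H](C)/C=C(\C(C)=O)C(OC(C)=O)[C@H](C)CC | intermediate
26 | 2-[(Z)-2-iodoethenyl]-4-methyl-3-[(3E,5R)-5-methyl-2-oxohept-3-en-3-yl]-6-[(tert-butyldimethylsilyl)oxy]cyclohexan-1-one (ring centres as in 27) | I/C=C\[C@H]1C(=O)[C@H](O[Si](C)(C)C(C)(C)C)C[C@@H](C)[C@@H]1/C(C(C)=O)=C\[C@H](C)CC | intermediate
27 | trans-fused 5-acetyl-6-[(2R)-butan-2-yl]-2-[(tert-butyldimethylsilyl)oxy]-4-methyl-3,4,4a,5,6,8a-hexahydronaphthalen-1(2H)-one | CC[C@@H](C)[C@H]1C=C[C@H]2C(=O)[C@H](O[Si](C)(C)C(C)(C)C)C[C@@H](C)[C@@H]2[C@H]1C(C)=O | intermediate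
28 | trans-fused 5-acetyl-6-[(2R)-butan-2-yl]-2-hydroxy-4-methyl-3,4,4a,5,6,8a-hexahydronaphthalen-1(2H)-one | CC[C@@H](C)[C@H]1C=C[C@H]2C(=O)[C@H](O)C[C@@H](C)[C@@H]2[C@H]1C(C)=O | intermediate
29 | methyl 3-oxobutanoate | COC(=O)CC(C)=O | starting material
30 | methyl (E)-3-{[(trifluoromethyl)sulfonyl]oxy}but-2-enoate | COC(=O)/C=C(\C)OS(=O)(=O)C(F)(F)F | intermediate
31 | 5-tert-butyl 1-methyl (E)-3-methylpent-2-enedioate | COC(=O)/C=C(\C)CC(=O)OC(C)(C)C | intermediate
32 | (E)-5-tert-butoxy-3-methyl-5-oxopent-2-enoic acid | OC(=O)/C=C(\C)CC(=O)OC(C)(C)C | intermediate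
33 | C2 (E)-3-methylglutaconate (tert-butyl ester) of ketol 28 | CC[C@@H](C)[C@H]1C=C[C@H]2C(=O)[C@H](OC(=O)/C=C(\C)CC(=O)OC(C)(C)C)C[C@@H](C)[C@@H]2[C@H]1C(C)=O | intermediate
34 | tert-butyl ester of the target | CC[C@@H](C)[C@H]1C=C[C@H]2[C@H](O)[C@H](OC(=O)/C=C(\C)CC(=O)OC(C)(C)C)C[C@@H](C)[C@@H]2[C@H]1C(C)=O | intermediate
35 | (1S,2R,4R,4aS,5S,6S,8aR)-5-acetyl-6-[(2R)-butan-2-yl]-1-hydroxy-4-methyl-1,2,3,4,4a,5,6,8a-octahydronaphthalen-2-yl hydrogen (E)-3-methylpent-2-enedioate | CC[C@@H](C)[C@H]1C=C[C@H]2[C@H](O)[C@H](OC(=O)/C=C(\C)CC(=O)O)C[C@@H](C)[C@@H]2[C@H]1C(C)=O | target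

**Step count and risks**

Total: 24 steps. Longest linear sequence: 19 steps (1–6, 9–18, 22–24).

Steps most likely to fail:

- **Step 17.** The vinyl radical may take hydrogen before it cyclizes, or close at the α-carbon (5-exo), so that ring A does not form cleanly. The fallback sets out from 24: only the ionic half is run (LiN(SiMe3)2, THF, −78 → 0 °C, then aq. NH4Cl) and the iodovinyl cyclohexanone 26 is isolated. Iodine is exchanged for tin with Me6Sn2 and Pd(PPh3)4 (PhMe, 80 °C) to give the (Z)-alkenyltrimethylstannane F1. CuCl in DMF then closes ring A by tin-to-copper transmetalation and intramolecular 1,4-addition of the alkenylcopper, which can deliver carbon only to the β-carbon; protonation on work-up should follow the same facial preference. The fallback rejoins the route at 27.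

- **Step 9.** Carbonyl reduction of the alkynone may compete with conjugate hydroalumination, or the aldol of the hindered α-aluminated enone may be sluggish.

- **Step 23.** The acyl group may move from the C2 oxygen to the newly formed C1 alkoxide, or be lost by methanolysis, during the hydride reduction. The fallback sets out from 27: the C1 ketone is reduced while C2 still carries the silyl ether (NaBH4, MeOH, −40 °C; same axial attack) to give the (1S)-alcohol F2. This is protected as the methoxymethyl ether F3 (MOMCl, i-Pr2NEt). The silyl ether is removed (Bu4NF, AcOH, THF) to give the C2 alcohol F4, which is esterified with 32 (EDC·HCl, DMAP) to the diester F5. Me3SiBr (CH2Cl2, −30 → 0 °C, aqueous work-up) then cleaves the methoxymethyl ether and the tert-butyl ester together and arrives at 35.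

**Further compounds**

F1 | step 17 | 2-[(Z)-2-(trimethylstannyl)ethenyl] analogue of 26 | C[Sn](C)(C)/C=C\[C@H]1C(=O)[C@H](O[Si](C)(C)C(C)(C)C)C[C@@H](C)[C@@H]1/C(C(C)=O)=C\[C@H](C)CC
F2 | step 23 | (1S)-alcohol from 27 (C2 silyl ether kept) | CC[C@@H](C)[C@H]1C=C[C@H]2[C@H](O)[C@H](O[Si](C)(C)C(C)(C)C)C[C@@H](C)[C@@H]2[C@H]1C(C)=O
F3 | step 23 | C1 methoxymethyl ether of F2 | CC[C@@H](C)[C@H]1C=C[C@H]2[C@H](OCOC)[C@H](O[Si](C)(C)C(C)(C)C)C[C@@H](C)[C@@H]2[C@H]1C(C)=O
F4 | step 23 | C2 alcohol with C1 methoxymethyl ether | CC[C@@H](C)[C@H]1C=C[C@H]2[C@H](OCOC)[C@H](O)C[C@@H](C)[C@@H]2[C@H]1C(C)=O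
F5 | step 23 | C2 ester of F4 with 32 | CC[C@@H](C)[C@H]1C=C[C@H]2[C@H](OCOC)[C@H](OC(=O)/C=C(\C)CC(=O)OC(C)(C)C)C[C@@H](C)[C@@H]2[C@H]1C(C)=O
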